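## Analysis of the target

Target 25 is an isoflavone: a 4H-chromen-4-one (benzene ring A fused to pyranone ring C along C4a–C8a) that carries aryl ring B at C3. It has no stereocentre, so the whole problem is one of substitution pattern and functional-group tolerance. Ring A is a resorcinol (OH at C5 and C7). Ring B is substituted at five of its six carbons: C1' bonds to C3, C2' bears OH, C3' the 3-hydroxy-3-methylbutyl chain, C4' and C5' methoxy groups, and only C6' bears hydrogen. The tertiary alcohol of the chain sits where acid would ionise it and let the neighbouring 2'-OH close a 2,2-dimethylchroman, so the endgame must avoid acid. Ring C is opened by hydroxide at C2, and the three phenols must stay distinct from the two methyl ethers. The difficulty is therefore to assemble a crowded, acid-sensitive ring B, join it to C3, and still end with free hydroxyls at C5, C7 and C2'. The strategy rests on one feature: the fusion bond C4a–C8a of ring A is the α,β-bond of a vinylogous ester (O1–C8a=C4a–C4=O) in a monocyclic 4-pyranone. C8a is its electrophilic β-carbon and C4a its nucleophilic α-carbon, and the remaining four carbons of ring A (C8, C7, C6, C5) with their 1,3-oxygens are exactly an acetoacetate unit with a nucleophilic CH2 end (C8) and an electrophilic ester end (C5).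

## Retrosynthetic reasoning

**25 back to 23.** The last operations only unmask oxygen: the benzyl ether on O2' is cut by hydrogenolysis (24 to 25) and the triethylsilyl ether on the tertiary oxygen by buffered fluoride (23 to 24). Both are neutral, so the tertiary alcohol and the 2'-phenol are never exposed to acid together. The two groups are different because the benzyl ether must survive a silyl triflate and amine bases, while the tertiary alcohol only needs to be kept from quenching a silyl dienol ether.

**23 back to 15 and 19 (ring A).** The bonds C8–C8a and C4a–C5 are cut, which removes ring A as the four-carbon diene 19 and leaves bromopyranone 15 with ring B complete. Cutting here rather than in ring C means the crowded aryl–C3 bond is already in place on a small, symmetric heterocycle, and the step has to build only an unsubstituted resorcinol. The bromine on the pyranone α-carbon marks which C=C is annulated and is lost as HBr to return the pyranone unsaturation; the ester methoxy group of 19 is lost as methanol to aromatise. A concerted cycloadduct would place bromine on a quaternary ring-fusion carbon whose only β-hydrogen (on C8a) is neither acidic nor anti-periplanar. The forward reaction is therefore staged in one flask. Pyrylium salt 20 takes the CH2 terminus of 19 at the future C8a to give 21. HBr is lost from the still monocyclic, epimerisable 21 to give 22. The α-carbon of 22 then closes onto the ester.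

**15 back to 12 and 14.** The C3–C1' bond is cut to give boronate 12 and the symmetric dibromide 14. One C–Br bond of 14 is used for the cross-coupling and the other is kept as the handle for the key step, so a single halogenation provides both. The forward coupling must stop after one arylation.

**14 back to 13, and 19 back to 16.** The dibromide comes from 4-pyranone 13 by α-bromination at both nucleophilic α-carbons. The diene comes from methyl acetoacetate 16 by two O-silylations through 17 and dienolate 18.

**12 back to 9.** The C–B bond comes from the C–Br bond of 11, the silyl ether of 11 from alcohol 10, and the bromine of 10 from electrophilic substitution of 9. In 9 the position ortho to the benzyloxy group and para to a methoxy group is the more activated of the two free ring positions, and it is the carbon that becomes C1'.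

**9 back to 6.** The tertiary alcohol comes from Markovnikov hydration of the prenyl alkene of 8 under radical, non-acidic conditions. The benzyl ether of 8 replaces the methoxymethyl ether of 6 (through phenol 7) while the side chain is still an alkene, so the acid needed for that exchange never meets the tertiary alcohol.

**6 back to 1 and 3.** The aryl–CH2 bond is cut. The methoxymethyl ether 2 of phenol 1 is deprotonated between its two oxygen substituents to give aryllithium 4, the only way to place carbon regiospecifically at the future C3'. Arylcopper 5 is then alkylated by prenyl bromide 3. A benzyl ether cannot serve here because it would be metalated at its own CH2, which is why two phenol protecting groups are used in sequence.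

## Alternatives that were turned down

**Alternative 1:** Ring C is disconnected at C4–C4a and O1–C2 into phloroglucinol A3 and ring B acrylic acid A2, in which O2' and the side chain are tied up as a dihydrocoumarin lactone.
- Forward key step: in a strongly acidic dehydrating medium A2 acylates A3, and the neighbouring phenol then adds to the acrylate double bond to give the racemic isoflavanone A1.
- For it: it is short and convergent, and A3 is symmetric, so ring A has no regiochemical question. The lactone is inert to the acid that would destroy a free tertiary alcohol. Acylation of a phenol by an acrylic acid followed by oxa-Michael closure is a close precedent.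
- Against it: A1 is one oxidation level too low at C2–C3 and must be dehydrogenated in the presence of electron-rich phenols. The tertiary alcohol then has to be made last, by double addition of a methyl nucleophile to the lactone of a molecule that also offers a chromone C2/C4 electrophile and two acidic phenols. The lactone of A2 can itself acylate A3, and an α-aryl acrylic acid can oligomerise in strong acid.
- Comparison: this alternative is stronger on precedent and on step count to the ring system. The chosen route gives the correct C2=C3 oxidation level directly and has the side chain finished before the core exists, so its endgame is two neutral deprotections instead of organometallic chemistry on a finished flavonoid.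

**Alternative 2:** Ring C is disconnected at C3–C4 and O1–C8a into ring B enamine A5 and 2,4,6-trifluorobenzoyl chloride A6.
- Forward key step: A5 is acylated on carbon by A6, and after hydrolysis of the iminium the enol oxygen displaces an ortho fluorine to give the difluoroisoflavone A4.
- For it: every event has close precedent (enamine C-acylation, ring closure by nucleophilic aromatic substitution). The symmetric acid chloride fixes the regiochemistry, and the basic conditions suit the silyl and benzyl ethers.
- Against it: ring A arrives with fluorine where oxygen is needed. Two further C–F to C–O substitutions are required on an isoflavone whose C2 is attacked by the same oxygen nucleophiles, and the second substitution is slowed once the first donor is installed. A5 also needs a ring B homologated by two carbons, which lengthens the fragment synthesis.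
- Comparison: this alternative is clearly stronger on predictability of its key step. The chosen route delivers ring A with both hydroxyls free in the key step and uses the simpler boronate 12.

**Alternative 3:** The C3–C4 bond is disconnected by an intramolecular crossed benzoin reaction of keto aldehyde A8.
- Forward key step: a triazolium-derived carbene adds to the ring A aldehyde, and the acyl anion equivalent attacks the ring B ketone to give the racemic 3-hydroxychromanone A7, which must then be dehydrated to the isoflavone.
- For it: the aldehyde–ketone benzoin closure to 3-hydroxychromanones is established and mild, and the ring A pattern is fixed from the outset.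
- Against it: the acceptor ketone carries a triply donor-substituted ring with an ortho benzyloxy group, so it is both deactivated and hindered. A7 needs an extra elimination of a hindered tertiary alcohol next to an acid-sensitive silyl ether. A8 requires a ring B α-functionalised ketone and a selectively protected ring A aldehyde, which is the longest fragment preparation of all, and it carries three benzyl ethers.
- Comparison: it is as mild as the chosen route and stronger on precedent, but weaker on step economy. The chosen route makes ring A from a four-carbon unit that costs two steps and needs no later adjustment at C3.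

Key step: step 13

Remark on the chemistry: enoate 17 is used as an E/Z mixture and the ketene acetal of 19 is drawn Z. Neither geometry matters, because these carbons all end as sp2 atoms of ring A. Intermediate 21 is a racemic mixture of diastereomers and is drawn without configuration.

## Route

Step 1
Reactants: 1 3,4-dimethoxyphenol
Product: 2 1,2-dimethoxy-4-(methoxymethoxy)benzene
Conditions: MeOCH2Cl (1.3 equiv), iPr2NEt (2 equiv), CH2Cl2, 0 °C → rt
Reagents that add atoms: chloromethyl methyl ether, COCCl
Why: O-alkylation of the phenol by the oxocarbenium-type electrophile; the methoxymethyl ether is installed because it is the directing group for the ortho-metalation that follows.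

Step 2
Reactants: 2 1,2-dimethoxy-4-(methoxymethoxy)benzene; 3 prenyl bromide (1-bromo-3-methylbut-2-ene)
Product: 6 1,2-dimethoxy-4-(methoxymethoxy)-3-(3-methylbut-2-en-1-yl)benzene, via aryllithium 4 (not isolated), via arylcopper 5 (not isolated)
Conditions: n-BuLi (1.15 equiv), THF, 0 °C, 1.5 h; CuBr·SMe2 (1.2 equiv), −78 → −30 °C; 3 (1.5 equiv), −78 °C → rt
Reagents that add atoms: none
Why: Directed ortho-metalation: the C–H between the methoxymethoxy and methoxy groups is the most acidic and both oxygens hold the lithium of 4. Transmetalation to arylcopper 5 lets the allylic substitution on 3 occur at the primary carbon without allyl transposition or Wurtz coupling.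

Step 3
Reactants: 6 1,2-dimethoxy-4-(methoxymethoxy)-3-(3-methylbut-2-en-1-yl)benzene
Product: 7 3,4-dimethoxy-2-(3-methylbut-2-en-1-yl)phenol
Conditions: HCl (1.25 M in MeOH), 20–40 °C
Reagents that add atoms: none
Why: Acid-catalysed acetal methanolysis of the methoxymethyl ether; dilute acid near room temperature protonates the acetal oxygen far faster than the trisubstituted alkene, so the freed phenol should not close a chroman.

Step 4
Reactants: 7 3,4-dimethoxy-2-(3-methylbut-2-en-1-yl)phenol
Product: 8 1-(benzyloxy)-3,4-dimethoxy-2-(3-methylbut-2-en-1-yl)benzene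
Conditions: BnBr (1.2 equiv), K2CO3 (2 equiv), DMF, rt
Reagents that add atoms: benzyl bromide, BrCc1ccccc1
Why: Williamson etherification of the phenoxide; the benzyl ether is stable to silyl triflates, amines, fluoride and palladium coupling and is removed at the end without acid.

Step 5
Reactants: 8 1-(benzyloxy)-3,4-dimethoxy-2-(3-methylbut-2-en-1-yl)benzene
Product: 9 4-[2-(benzyloxy)-5,6-dimethoxyphenyl]-2-methylbutan-2-ol
Conditions: Co(acac)2 (0.2 equiv), PhSiH3 (2.5 equiv), O2 (1 atm), THF, rt; aq. Na2S2O3
Reagents that add atoms: dioxygen, O=O
Why: Mukaiyama hydration: a cobalt hydride formed from divalent cobalt, silane and O2 delivers a hydrogen atom to the less substituted alkene carbon, and the tertiary radical is trapped by O2 and reduced to the Markovnikov alcohol. The conditions are neutral, so the benzyl ether survives and no chroman can form; no stereocentre arises.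

Step 6
Reactants: 9 4-[2-(benzyloxy)-5,6-dimethoxyphenyl]-2-methylbutan-2-ol
Product: 10 4-[2-(benzyloxy)-3-bromo-5,6-dimethoxyphenyl]-2-methylbutan-2-ol
Conditions: NBS (1.05 equiv), MeCN, 0 °C → rt, dark
Reagents that add atoms: N-bromosuccinimide, O=C1CCC(=O)N1Br
Why: Electrophilic aromatic bromination: of the two free ring positions, the one ortho to the in-plane benzyloxy group and para to a methoxy group is more activated than the one with a single ortho oxygen and a para alkyl group. NBS releases no strong acid, so the tertiary alcohol is safe.

Step 7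
Reactants: 10 4-[2-(benzyloxy)-3-bromo-5,6-dimethoxyphenyl]-2-methylbutan-2-ol
Product: 11 {[4-(2-(benzyloxy)-3-bromo-5,6-dimethoxyphenyl)-2-methylbutan-2-yl]oxy}triethylsilane
Conditions: Et3SiOTf (1.3 equiv), 2,6-lutidine (2 equiv), CH2Cl2, 0 °C
Reagents that add atoms: triethylsilyl trifluoromethanesulfonate, CC[Si](CC)(CC)OS(=O)(=O)C(F)(F)F
Why: Silylation of a hindered tertiary alcohol needs the silyl triflate with a hindered pyridine base; the ether keeps the hydroxyl from protonating the silyl diene later.

Step 8
Reactants: 11 {[4-(2-(benzyloxy)-3-bromo-5,6-dimethoxyphenyl)-2-methylbutan-2-yl]oxy}triethylsilane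
Product: 12 2-[2-(benzyloxy)-4,5-dimethoxy-3-(3-methyl-3-triethylsilyloxybutyl)phenyl]-4,4,5,5-tetramethyl-1,3,2-dioxaborolane
Conditions: B2pin2 (1.5 equiv), Pd(dppf)Cl2 (5 mol %), KOAc (3 equiv), 1,4-dioxane, 90 °C
Reagents that add atoms: bis(pinacolato)diboron, CC1(C)OB(OC1(C)C)B1OC(C)(C)C(C)(C)O1
Why: Miyaura borylation of the aryl bromide; the weak acetate base gives the boronate without coupling it further, and the silyl and benzyl ethers are inert.

Step 9
Reactants: 13 4H-pyran-4-one
Product: 14 3,5-dibromo-4H-pyran-4-one
Conditions: Br2 (2.2 equiv), CH2Cl2, 0 °C → rt; then pyridine (3 equiv), 0 °C → rt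
Reagents that add atoms: bromine, BrBr
Why: Electrophilic α-bromination of a vinylogous ester: C3 and C5 are the nucleophilic carbons of the two O–C=C–C=O units, and pyridine takes up HBr so that the pyranone is restored after each substitution.

Step 10
Reactants: 12 2-[2-(benzyloxy)-4,5-dimethoxy-3-(3-methyl-3-triethylsilyloxybutyl)phenyl]-4,4,5,5-tetramethyl-1,3,2-dioxaborolane; 14 3,5-dibromo-4H-pyran-4-one
Product: 15 3-bromo-5-[2-(benzyloxy)-4,5-dimethoxy-3-(3-methyl-3-triethylsilyloxybutyl)phenyl]-4H-pyran-4-one
Conditions: 14 (3 equiv), Pd(PPh3)4 (5 mol %), K3PO4 (2 equiv), 1,4-dioxane/H2O 10:1, 70 °C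
Reagents that add atoms: none
Why: Suzuki–Miyaura coupling: zerovalent palladium inserts into a C–Br bond α to the carbonyl, as with 3-halochromones. With the symmetric dibromide in threefold excess the first arylation should dominate, the second is slowed by the new ortho-substituted aryl group, and surplus 14 is recovered.

Step 11
Reactants: 16 methyl acetoacetate
Product: 17 methyl 3-(trimethylsilyloxy)but-2-enoate
Conditions: Me3SiCl (1.5 equiv), Et3N (1.5 equiv), hexane, rt
Reagents that add atoms: chlorotrimethylsilane, C[Si](C)(C)Cl
Why: O-silylation of the enol of a β-keto ester under amine base; the geometry of the enoate is irrelevant for the next step.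

Step 12
Reactants: 17 methyl 3-(trimethylsilyloxy)but-2-enoate
Product: 19 (Z)-1-methoxy-1,3-bis(trimethylsilyloxy)buta-1,3-diene, via lithium dienolate 18 (not isolated)
Conditions: LiN(iPr)2 (1.1 equiv), THF, −78 °C; Me3SiCl (1.2 equiv), −78 °C → rt
Reagents that add atoms: chlorotrimethylsilane, C[Si](C)(C)Cl
Why: Kinetic γ-deprotonation of the silyl enol ether gives dienolate 18, which is trapped on oxygen to give the 1,3-bis(silyloxy)diene; the diene is distilled and used fresh.

Step 13
Reactants: 15 3-bromo-5-[2-(benzyloxy)-4,5-dimethoxy-3-(3-methyl-3-triethylsilyloxybutyl)phenyl]-4H-pyran-4-one; 19 (Z)-1-methoxy-1,3-bis(trimethylsilyloxy)buta-1,3-diene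
Product: 23 2'-benzyloxy-5,7-dihydroxy-4',5'-dimethoxy-3'-(3-methyl-3-triethylsilyloxybutyl)isoflavone, via silyloxypyrylium triflate 20 (not isolated), via bromo dihydropyranone keto ester 21 (not isolated), via pyranone keto ester 22 (not isolated)
Conditions: Me3SiOTf (1.2 equiv), CH2Cl2, 0 → 20 °C, 1 h; 19 (2 equiv), −78 → 0 °C; Et3N (6 equiv), MeOH (10 equiv), 0 → 20 °C; DBU (4 equiv), 40 °C; aq. NH4Cl
Reagents that add atoms: none
Why: Proposed new method: a formal (4+2) annulation of a 1,3-bis(silyloxy)diene across the brominated C=C of a monocyclic 4-pyranone, run stepwise in one flask; the closest known reaction types are the cycloaddition–aromatisation of such dienes with haloquinones and with chromones bearing an acceptor at C3, the silyl-triflate-mediated addition of silyl enol ethers and silyloxydienes to C2 of chromones and 4-pyranones through their 4-silyloxypyrylium salts, and the base-induced loss of HBr from 3-bromochroman-4-ones. O-Silylation of 15 gives pyrylium salt 20, whose C2 (the future C8a) takes the CH2 terminus of 19 in a vinylogous Mukaiyama–Michael addition (bond C8–C8a), and methanolysis of the silyl enol ethers gives bromoketone 21. In 21 the bromine-bearing carbon is epimerisable, so an anti-periplanar H–C2/Br–C3 arrangement is available and Et3N removes HBr to restore the pyranone in 22; a concerted cycloadduct would instead hold bromine on a quaternary ring-fusion carbon with no such hydrogen, which is why the two bonds are made one after the other. DBU then forms the dienolate of 22 that runs over C8, C8a and C4a, and its α-carbon C4a attacks the ester carbon in a 6-exo-trig (enolexo) Dieckmann-type closure (bond C4a–C5) that expels methanol, after which tautomerisation gives the resorcinol ring A. No stereocentre is created in 23, because the one at C8a in 21 is erased when HBr leaves. The step needs site selectivity between C2 and C6 of 20, expected because bromine is small and inductively electron-withdrawing whereas the twisted, ortho-substituted ring B shields C6, and an adduct at C6 could neither lose HBr nor aromatise. It also needs diene regiochemistry, which is secured because only the CH2 terminus of 19 is nucleophilic toward the pyrylium carbon and only the ester carbon can reach C4a through a six-membered transition state.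

Step 14
Reactants: 23 2'-benzyloxy-5,7-dihydroxy-4',5'-dimethoxy-3'-(3-methyl-3-triethylsilyloxybutyl)isoflavone
Product: 24 2'-benzyloxy-5,7-dihydroxy-3'-(3-hydroxy-3-methylbutyl)-4',5'-dimethoxyisoflavone
Conditions: Bu4NF (3 equiv), AcOH (3 equiv), THF, rt → 40 °C
Reagents that add atoms: none
Why: Fluoride-induced Si–O cleavage; acetic acid buffers the phenoxides so that ring C is not attacked at C2, and no acid strong enough to ionise the tertiary alcohol is present.

Step 15
Reactants: 24 2'-benzyloxy-5,7-dihydroxy-3'-(3-hydroxy-3-methylbutyl)-4',5'-dimethoxyisoflavone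
Product: 25 2',5,7-trihydroxy-3'-(3-hydroxy-3-methylbutyl)-4',5'-dimethoxyisoflavone
Conditions: H2 (1 atm), 10% Pd/C, EtOAc/MeOH, rt
Reagents that add atoms: none
Why: Catalytic hydrogenolysis of the benzyl aryl ether under neutral conditions; the trisubstituted vinylogous-ester C2=C3 bond is reduced much more slowly, so the reaction is stopped at complete debenzylation.

## Compound list

1 | 3,4-dimethoxyphenol | COc1ccc(O)cc1OC | starting material
2 | 1,2-dimethoxy-4-(methoxymethoxy)benzene | COCOc1ccc(OC)c(OC)c1 | intermediate
3 | prenyl bromide (1-bromo-3-methylbut-2-ene) | CC(C)=CCBr | starting material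
4 | [2,3-dimethoxy-6-(methoxymethoxy)phenyl]lithium | [Li]c1c(OCOC)ccc(OC)c1OC | intermediate
5 | [2,3-dimethoxy-6-(methoxymethoxy)phenyl]copper | [Cu]c1c(OCOC)ccc(OC)c1OC | intermediate
6 | 1,2-dimethoxy-4-(methoxymethoxy)-3-(3-methylbut-2-en-1-yl)benzene | COCOc1ccc(OC)c(OC)c1CC=C(C)C | intermediate
7 | 3,4-dimethoxy-2-(3-methylbut-2-en-1-yl)phenol | COc1ccc(O)c(CC=C(C)C)c1OC | intermediate
8 | 1-(benzyloxy)-3,4-dimethoxy-2-(3-methylbut-2-en-1-yl)benzene | COc1ccc(OCc2ccccc2)c(CC=C(C)C)c1OC | intermediate
9 | 4-[2-(benzyloxy)-5,6-dimethoxyphenyl]-2-methylbutan-2-ol | COc1ccc(OCc2ccccc2)c(CCC(C)(C)O)c1OC | intermediate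
10 | 4-[2-(benzyloxy)-3-bromo-5,6-dimethoxyphenyl]-2-methylbutan-2-ol | COc1cc(Br)c(OCc2ccccc2)c(CCC(C)(C)O)c1OC | intermediate
11 | {[4-(2-(benzyloxy)-3-bromo-5,6-dimethoxyphenyl)-2-methylbutan-2-yl]oxy}triethylsilane | COc1cc(Br)c(OCc2ccccc2)c(CCC(C)(C)O[Si](CC)(CC)CC)c1OC | intermediate
12 | 2-[2-(benzyloxy)-4,5-dimethoxy-3-(3-methyl-3-triethylsilyloxybutyl)phenyl]-4,4,5,5-tetramethyl-1,3,2-dioxaborolane | COc1cc(B2OC(C)(C)C(C)(C)O2)c(OCc2ccccc2)c(CCC(C)(C)O[Si](CC)(CC)CC)c1OC | intermediate
13 | 4H-pyran-4-one | O=c1ccocc1 | starting material
14 | 3,5-dibromo-4H-pyran-4-one | O=c1c(Br)cocc1Br | intermediate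
15 | 3-bromo-5-[2-(benzyloxy)-4,5-dimethoxy-3-(3-methyl-3-triethylsilyloxybutyl)phenyl]-4H-pyran-4-one | O=c1c(Br)cocc1-c1cc(OC)c(OC)c(CCC(C)(C)O[Si](CC)(CC)CC)c1OCc1ccccc1 | intermediate
16 | methyl acetoacetate | COC(=O)CC(C)=O | starting material
17 | methyl 3-(trimethylsilyloxy)but-2-enoate (E/Z mixture) | COC(=O)C=C(C)O[Si](C)(C)C | intermediate
18 | lithium 1-methoxy-3-(trimethylsilyloxy)buta-1,3-dien-1-olate (dienolate of 17) | CO/C([O-])=C/C(=C)O[Si](C)(C)C.[Li+] | intermediate
19 | (Z)-1-methoxy-1,3-bis(trimethylsilyloxy)buta-1,3-diene | CO/C(O[Si](C)(C)C)=C/C(=C)O[Si](C)(C)C | intermediate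
20 | 3-[2-(benzyloxy)-4,5-dimethoxy-3-(3-methyl-3-triethylsilyloxybutyl)phenyl]-5-bromo-4-(trimethylsilyloxy)pyrylium trifluoromethanesulfonate | C[Si](C)(C)Oc1c(Br)c[o+]cc1-c1cc(OC)c(OC)c(CCC(C)(C)O[Si](CC)(CC)CC)c1OCc1ccccc1.[O-]S(=O)(=O)C(F)(F)F | intermediate
21 | methyl 4-{5-[2-(benzyloxy)-4,5-dimethoxy-3-(3-methyl-3-triethylsilyloxybutyl)phenyl]-3-bromo-4-oxo-3,4-dihydro-2H-pyran-2-yl}-3-oxobutanoate (racemic, mixture of diastereomers) | COC(=O)CC(=O)CC1OC=C(c2cc(OC)c(OC)c(CCC(C)(C)O[Si](CC)(CC)CC)c2OCc2ccccc2)C(=O)C1Br | intermediate
22 | methyl 4-{5-[2-(benzyloxy)-4,5-dimethoxy-3-(3-methyl-3-triethylsilyloxybutyl)phenyl]-4-oxo-4H-pyran-2-yl}-3-oxobutanoate | COC(=O)CC(=O)Cc1cc(=O)c(co1)-c1cc(OC)c(OC)c(CCC(C)(C)O[Si](CC)(CC)CC)c1OCc1ccccc1 | intermediate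
23 | 2'-benzyloxy-5,7-dihydroxy-4',5'-dimethoxy-3'-(3-methyl-3-triethylsilyloxybutyl)isoflavone | O=c1c(-c2cc(OC)c(OC)c(CCC(C)(C)O[Si](CC)(CC)CC)c2OCc2ccccc2)coc2cc(O)cc(O)c12 | intermediate
24 | 2'-benzyloxy-5,7-dihydroxy-3'-(3-hydroxy-3-methylbutyl)-4',5'-dimethoxyisoflavone | O=c1c(-c2cc(OC)c(OC)c(CCC(C)(C)O)c2OCc2ccccc2)coc2cc(O)cc(O)c12 | intermediate
25 | 2',5,7-trihydroxy-3'-(3-hydroxy-3-methylbutyl)-4',5'-dimethoxyisoflavone | COc1cc(-c2coc3cc(O)cc(O)c3c2=O)c(O)c(CCC(C)(C)O)c1OC | target

## Step count and least certain steps

Total: 15 steps. Longest linear sequence: 12 steps (steps 1–8, 10, 13, 14, 15).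

**Step 13 (key step).**
- What may go wrong: the diene may add at C6 of pyrylium salt 20 instead of C2, because the difference between a bromine and an aryl neighbour is only moderate. Retro-oxa-Michael opening of the dihydropyranone ring of 21 may compete with loss of HBr. The Dieckmann-type closure of 22 may stall, because the β-keto ester is first deprotonated at its central CH2, which deactivates the ester. The silyl ether may be lost if triflic acid is not buffered.
- Fallback by known chemistry, from 12 to 25: purchased 2,4,6-trihydroxyacetophenone is dibenzylated (BnBr, K2CO3) to 1-[2,4-bis(benzyloxy)-6-hydroxyphenyl]ethanone F1. Condensation with DMF dimethyl acetal gives (E)-1-[2,4-bis(benzyloxy)-6-hydroxyphenyl]-3-(dimethylamino)prop-2-en-1-one F2, and I2 cyclises it to 5,7-bis(benzyloxy)-3-iodo-4H-chromen-4-one F3. Suzuki coupling of F3 with boronate 12 (Pd(PPh3)4, K3PO4) gives 2',5,7-tris(benzyloxy)-4',5'-dimethoxy-3'-(3-methyl-3-triethylsilyloxybutyl)isoflavone F4. Bu4NF/AcOH gives 2',5,7-tris(benzyloxy)-3'-(3-hydroxy-3-methylbutyl)-4',5'-dimethoxyisoflavone F5, and hydrogenolysis over Pd/C gives 25. Ring A is then bought in instead of built.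

**Step 10 (single Suzuki coupling).**
- What may go wrong: double arylation of the symmetric dibromide, protodeboronation of the electron-rich ortho-alkoxy boronate, or opening of the pyranone by aqueous base.
- Fallback, from 13 to 15: the two halogens are differentiated. Monobromination of 13 (Br2, 1 equiv, then pyridine) gives 3-bromo-4H-pyran-4-one F6, and α-iodination (I2, pyridine) gives 3-bromo-5-iodo-4H-pyran-4-one F7. F7 is coupled with 12 at the more reactive C–I bond at room temperature to give 15, so that selectivity rests on the halide and not on stoichiometry.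

**Step 6 (bromination).**
- What may go wrong: competing substitution at the other free ring position (ortho to the C5 methoxy group), which would give a regioisomeric bromide that is hard to separate.
- Fallback, from 9 to 10: the benzyl ether of 9 is hydrogenolysed (H2, Pd/C) to 2-(3-hydroxy-3-methylbutyl)-3,4-dimethoxyphenol F8. Its free hydroxyl directs NBS (CH2Cl2, −78 °C) to the only open ortho position (para is blocked), giving 6-bromo-2-(3-hydroxy-3-methylbutyl)-3,4-dimethoxyphenol F9. Benzylation (BnBr, K2CO3) returns 10.

**Step 15 (hydrogenolysis).**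
- What may go wrong: saturation of the C2=C3 bond of ring C may compete with debenzylation, or the catalyst may be slowed by the polyphenol.
- Fallback, from 23 to 25: the order and the method are changed. The benzyl ether of 23 is cleaved with BCl3 and pentamethylbenzene in CH2Cl2 at −78 °C while the tertiary oxygen is still silylated, giving 2',5,7-trihydroxy-4',5'-dimethoxy-3'-(3-methyl-3-triethylsilyloxybutyl)isoflavone F10. Bu4NF/AcOH then gives 25.

## Further compounds

F1 | step 13 | 1-[2,4-bis(benzyloxy)-6-hydroxyphenyl]ethanone | CC(=O)c1c(O)cc(OCc2ccccc2)cc1OCc1ccccc1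
F2 | step 13 | (E)-1-[2,4-bis(benzyloxy)-6-hydroxyphenyl]-3-(dimethylamino)prop-2-en-1-one | CN(C)/C=C/C(=O)c1c(O)cc(OCc2ccccc2)cc1OCc1ccccc1
F3 | step 13 | 5,7-bis(benzyloxy)-3-iodo-4H-chromen-4-one | O=c1c(I)coc2cc(OCc3ccccc3)cc(OCc3ccccc3)c12
F4 | step 13 | 2',5,7-tris(benzyloxy)-4',5'-dimethoxy-3'-(3-methyl-3-triethylsilyloxybutyl)isoflavone | O=c1c(-c2cc(OC)c(OC)c(CCC(C)(C)O[Si](CC)(CC)CC)c2OCc2ccccc2)coc2cc(OCc3ccccc3)cc(OCc3ccccc3)c12
F5 | step 13 | 2',5,7-tris(benzyloxy)-3'-(3-hydroxy-3-methylbutyl)-4',5'-dimethoxyisoflavone | O=c1c(-c2cc(OC)c(OC)c(CCC(C)(C)O)c2OCc2ccccc2)coc2cc(OCc3ccccc3)cc(OCc3ccccc3)c12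
F6 | step 10 | 3-bromo-4H-pyran-4-one | O=c1ccocc1Br
F7 | step 10 | 3-bromo-5-iodo-4H-pyran-4-one | O=c1c(Br)cocc1I
F8 | step 6 | 2-(3-hydroxy-3-methylbutyl)-3,4-dimethoxyphenol | COc1ccc(O)c(CCC(C)(C)O)c1OC
F9 | step 6 | 6-bromo-2-(3-hydroxy-3-methylbutyl)-3,4-dimethoxyphenol | COc1cc(Br)c(O)c(CCC(C)(C)O)c1OC
F10 | step 15 | 2',5,7-trihydroxy-4',5'-dimethoxy-3'-(3-methyl-3-triethylsilyloxybutyl)isoflavone | O=c1c(-c2cc(OC)c(OC)c(CCC(C)(C)O[Si](CC)(CC)CC)c2O)coc2cc(O)cc(O)c12
A1 | alternative 1 | racemic 5,7-dihydroxy-3-(5,6-dimethoxy-2-oxochroman-8-yl)chroman-4-one | O=C1c2c(O)cc(O)cc2OCC1c1cc(OC)c(OC)c2CCC(=O)Oc12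
A2 | alternative 1 | 2-(5,6-dimethoxy-2-oxochroman-8-yl)prop-2-enoic acid | C=C(C(=O)O)c1cc(OC)c(OC)c2CCC(=O)Oc12
A3 | alternative 1 | phloroglucinol (benzene-1,3,5-triol) | Oc1cc(O)cc(O)c1
A4 | alternative 2 | 2'-benzyloxy-5,7-difluoro-4',5'-dimethoxy-3'-(3-methyl-3-triethylsilyloxybutyl)isoflavone | O=c1c(-c2cc(OC)c(OC)c(CCC(C)(C)O[Si](CC)(CC)CC)c2OCc2ccccc2)coc2cc(F)cc(F)c12
A5 | alternative 2 | (E)-4-{2-[2-(benzyloxy)-4,5-dimethoxy-3-(3-methyl-3-triethylsilyloxybutyl)phenyl]ethenyl}morpholine | O1CCN(CC1)/C=C/c1cc(OC)c(OC)c(CCC(C)(C)O[Si](CC)(CC)CC)c1OCc1ccccc1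
A6 | alternative 2 | 2,4,6-trifluorobenzoyl chloride | O=C(Cl)c1c(F)cc(F)cc1F
A7 | alternative 3 | racemic 5,7-bis(benzyloxy)-3-[2-(benzyloxy)-4,5-dimethoxy-3-(3-methyl-3-triethylsilyloxybutyl)phenyl]-3-hydroxychroman-4-one | O=C1c2c(OCc3ccccc3)cc(OCc3ccccc3)cc2OCC1(O)c1cc(OC)c(OC)c(CCC(C)(C)O[Si](CC)(CC)CC)c1OCc1ccccc1
A8 | alternative 3 | 2,4-bis(benzyloxy)-6-{2-[2-(benzyloxy)-4,5-dimethoxy-3-(3-methyl-3-triethylsilyloxybutyl)phenyl]-2-oxoethoxy}benzaldehyde | O=Cc1c(OCc2ccccc2)cc(OCc2ccccc2)cc1OCC(=O)c1cc(OC)c(OC)c(CCC(C)(C)O[Si](CC)(CC)CC)c1OCc1ccccc1
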